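All constants were chosen freely; the rest is arithmetic.

A small charge of L, 10 mM, stood against 13.0 mM of D, and I wanted the X in each flask at 6.0 s.

in all of them: D 13.0 mM; time 6.0 s
- larch: L 10 mM (fed, over 0.60 s); temperature 5 °C; all else is in the flask from the start; the feed brings no volume worth counting
- maple: L 10 mM (fed, over 2.5 s); the addition at −35 °C, then warmed to 5 °C; the feed brings no volume worth counting
- cedar: L 10 mM (fed, over 2.5 s); temperature 5 °C; all else is in the flask from the start; the feed brings no volume worth counting
- alder: L 10 mM; temperature 5 °C; everything together at the start

    L + D → L.D (k1 = 9.1 /M/s, Ea1 = 45.0 kJ/mol)
    D + L.D → D.L.D (k2 = 24 /M/s, Ea2 = 50.0 kJ/mol)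
    L + D.L.D → X (k3 = 160 /M/s, Ea3 = 42.0 kJ/mol)
    (constants at 5 °C)

- percentages count the L that a species holds: one X counts as two
- constants are those at 5 °C; use the activation energies for any other temperature

* which flask leads in amount of X, in percent of the L charged ("all alike" within 1.5 percentage points) (larch / maple / cedar / alder / all alike)
* how much X is there at the end, in percent of the L charged: larch
* how much X is there at the end, in percent of the L charged: maple
* how much X is there at the end, in percent of the L charged: cedar
* how much X is there at the end, in percent of the L charged: alder

L reached X by a relay: the first step made L.D, the second turned it into D.L.D, and the third spent D.L.D on another L. The concentration I watched was [D], which multiplies [L.D] in the second step. At the charged [D] the lifetime of L.D was 3.21 s, and at the charged [L] the lifetime of D.L.D was 0.625 s, so L.D lasted longer than D.L.D; both are lifetimes for the start, since I took the concentrations as charged. Their sum, 3.83 s, I called the relay lag, the time the two adducts take to fill before X comes at the pace of the first step; the trade calls this an induction period.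

I took two extreme versions of alder. If the relay passed everything on at once, each first step would take two L and two D, and the second-order integral over 6.0 s put X at 62.7 %. If the relay stalled at L.D, alder would hold no X. The real alder had to lie between, and its time exceeded the lag, so I ran the same integral over the 2.17 s that remained, which gave 35.3 % as my figure.

A steady feed delivers its L on average at half its time, so I took that much off the clock of larch and cedar. I wrote off the whole feed in maple, which ran at −35 °C. That put alder first.

The forecast also chose alder, with 31.2 % there, 29.4 % in larch, 23.3 % in cedar and 15 % in maple, holding that “every delay in getting L into the flask costs X”. My alder figure stood above its figure.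

The simulation put alder first, with 31.0 % in alder, 29.2 % in larch, 23.3 % in cedar and 14.8 % in maple.

Alder still held 46 % of its L unbound at 6.00 s. Left until 60.0 s, alder reached 89.9 % and maple 89.8 %. I then took alder read at 10 s: the same lag left 6.17 s, the integral gave 63.4 %, and the flask held 51.3 % of X.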